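I began from a ratio of 32.0 %, the base load L, defined as the electrophile lost in the eta run by 80.0 min over the equivalents of free base in maple. It is a reading with scatter, and it supposes that electrophile, the limiting reagent, gives target with nucleophile and sets free one acid per electrophile lost, which free base binds.

common to all: electrophile 0.059 M
- eta: nucleophile 2.5 equiv; free base 1.3 equiv; run made earlier
- epsilon: nucleophile 2.5 equiv; free base 2.9 equiv; run made earlier
- maple: nucleophile 2.50 equiv; free base 1.00 equiv; time 80 min
- elm: nucleophile 2.50 equiv; free base 2.00 equiv; time 80 min

- eta (time / min: electrophile / %, target / %): 6.00: 96, 3; 15.0: 96, 4; 30.0: 88, 11; 80.0: 68, 20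
- epsilon (time / min: electrophile / %, target / %): 20.0: 95, 7; 40.0: 84, 6; 60.0: 79, 17; 80.0: 74, 25

(each reading ± 2 percentage points)

- part of the electrophile that has reacted at the end, maple
- part of the electrophile that has reacted at the end, elm
- what raising the equivalents of free base from its lowest to its highest value here does to the part of the electrophile that has reacted (changes below 5 percentage points count as none) (it falls / no change / it rises)

- a reading or a percentage of target counts all its forms, free or not

My first question was whether free base speeds the loss. Going from 1.3 equiv in eta to 2.9 equiv in epsilon took the loss at that time from 32.0 % to 26.0 %, a ratio of 0.813, so the loss did not grow with the base. The gap of 6 percentage points stood against 2.8 points for the scatter of a difference, so I did not trust it as a fall either.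

My second question was whether free base could give out. In maple, L is about a third of the charge, which leaves 68.0 % of it unbound on my supposition, and in elm the load is 16.0 %. On that supposition free base did not give out in either flask, so my own reckoning, which was not the forecast's, took the mean loss of the two runs, 29.0 %, for maple and elm alike.

The forecast differed from my single figure: it gave 30 % (24 % to 37 %) for maple, 28 % (23 % to 33 %) for elm, and no change, on this ground: “Base therefore has little kinetic role”.

The flasks gave 31.1 % in maple and 31.1 % in elm, so no change, with a change of 0.073 points.

    electrophile + target → side product (k = 6.72 L mol⁻¹ h⁻¹)
    nucleophile + acid set free ⇌ protonated nucleophile, settled at all times (K = 260 L mol⁻¹)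
    crystals ⇌ target, rate k3*(cs3 - [target]) while solid is left; crystals form when [target] > cs3 (solubility = 26.0 mM, k = 2.65 h⁻¹)
    electrophile + nucleophile → acid set free + target (k = 1.67 L mol⁻¹ h⁻¹)
    acid set free + free base ⇌ salt of the base, settled at all times (K = 6200 L mol⁻¹)

During the 80 min of maple, electrophile and nucleophile made target and acid set free, and target took electrophile into side product, which held 10.2 %, while 23.1 % of the free base went, below L. In elm left until 5.0 h, electrophile had fallen to 21 % and side product held 44.3 %, which made the load 39.3 %, while the free base had lost 26.7 %.

The readings were generated by integration for substances that don't exist; the scatter is artificial.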